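Numbering: O1, C2, C3, C4 and C4a–C8a are rings C and A. C1'–C6' is ring B. Ring D is the dimethylpyran fused at C4'/C5'.
Retrosynthesis: the two O-allyl caps come off first. Then C4–C4a is cut while ring B is moved back from C3 to C4 (a retro 1,2-aryl shift), which unfolds ring C into the linear mesylate ArA–O–CH2–CH(OMs)–CH2–ArB. Then C4–C1' is cut (aryllithium plus epoxide), and last O1–C2 (phenoxide plus glycidyl nosylate).
Forward: ring D is closed first on a bromoresorcinol (ring B) and the prenyl group follows at C3'. Rings A and B are then joined through a three-carbon chain, and ring C is closed last.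
Enabling feature: C1' is para to O4' and ortho to O2', so ring B can bridge C3/C4 as a phenonium ion. C4a is para to O7 and ortho to O1, so ring A can open that ion at C4.
Stereochemistry: C3 comes from (R)-glycidyl nosylate and is inverted once, when ring B displaces the mesylate. The (R)-mesylate maps onto the (3R)-isoflavan.

Key step: step 8

Step 1
Reactants: 1 4-bromobenzene-1,3-diol (4-bromoresorcinol); 2 3-methylbut-2-enal
Product: 3 6-bromo-2,2-dimethyl-2H-chromen-7-ol
Conditions: ethylenediammonium diacetate (10 mol %), toluene, reflux, Dean–Stark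
Reagents that add atoms: none
Why: Amine-catalysed Knoevenagel-type condensation of the enal at C6 of 1 (ortho to one hydroxyl, para to the other, less crowded than C2) should give an o-quinone methide that closes ring D by oxa-6π electrocyclisation, the standard chromene annulation of resorcinols.

Step 2
Reactants: 3 6-bromo-2,2-dimethyl-2H-chromen-7-ol; 4 1-bromo-3-methylbut-2-ene (prenyl bromide)
Product: 5 6-bromo-2,2-dimethyl-8-(3-methylbut-2-en-1-yl)-2H-chromen-7-ol
Conditions: NaH, toluene, 0 °C, then 4, rt
Reagents that add atoms: none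
Why: ortho-C-alkylation of a sodium phenoxide in a non-polar solvent, where the tight ion pair shields oxygen, should place the prenyl group at C8, the only free ortho position and the carbon between the two oxygens.

Step 3
Reactants: 5 6-bromo-2,2-dimethyl-8-(3-methylbut-2-en-1-yl)-2H-chromen-7-ol
Product: 6 6-bromo-2,2-dimethyl-8-(3-methylbut-2-en-1-yl)-7-(prop-2-en-1-yloxy)-2H-chromene
Conditions: allyl bromide, K2CO3, DMF, 50 °C
Reagents that add atoms: allyl bromide C=CCBr
Why: Williamson ether synthesis caps the phenol that would quench the aryllithium of step 6 and attack the mesylate of step 8, allyl being chosen because an ortho-lithiated silyl ether would suffer silyl migration and because allyl leaves under neutral conditions.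

Step 4
Reactants: 7 benzene-1,3-diol (resorcinol)
Product: 8 3-(prop-2-en-1-yloxy)phenol
Conditions: allyl bromide (1 equiv), K2CO3, acetone, reflux
Reagents that add atoms: allyl bromide C=CCBr
Why: Williamson mono-alkylation of a symmetrical diphenol with one equivalent of halide, the mono-ether being separable from resorcinol and the diether by extraction and chromatography.

Step 5
Reactants: 8 3-(prop-2-en-1-yloxy)phenol; 9 [(2R)-oxiran-2-yl]methyl 3-nitrobenzenesulfonate ((R)-glycidyl nosylate)
Product: 10 (2R)-2-{[3-(prop-2-en-1-yloxy)phenoxy]methyl}oxirane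
Conditions: K2CO3, DMF, 40 °C
Reagents that add atoms: none
Why: SN2 displacement of the primary nosylate by the phenoxide, which for this leaving group is favoured over attack on the epoxide, forms O1–C2 without touching the stereocentre, so the (R) descriptor is carried over.

Step 6
Reactants: 6 6-bromo-2,2-dimethyl-8-(3-methylbut-2-en-1-yl)-7-(prop-2-en-1-yloxy)-2H-chromene; 10 (2R)-2-{[3-(prop-2-en-1-yloxy)phenoxy]methyl}oxirane
Product: 12 (2R)-1-[2,2-dimethyl-8-(3-methylbut-2-en-1-yl)-7-(prop-2-en-1-yloxy)-2H-chromen-6-yl]-3-[3-(prop-2-en-1-yloxy)phenoxy]propan-2-ol, via aryllithium 11 (not isolated)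
Conditions: n-BuLi, THF, −78 °C; then BF3·OEt2 and 10, −78 °C; aq NaHCO3
Reagents that add atoms: none
Why: Bromine–lithium exchange followed by BF3-assisted SN2 opening of the terminal epoxide at its unsubstituted carbon forms C4–C1' and leaves the carbinol stereocentre untouched, the low temperature sparing the allyl ethers and the allylic CH2 of the prenyl group.

Step 7
Reactants: 12 (2R)-1-[2,2-dimethyl-8-(3-methylbut-2-en-1-yl)-7-(prop-2-en-1-yloxy)-2H-chromen-6-yl]-3-[3-(prop-2-en-1-yloxy)phenoxy]propan-2-ol
Product: 13 (2R)-1-[2,2-dimethyl-8-(3-methylbut-2-en-1-yl)-7-(prop-2-en-1-yloxy)-2H-chromen-6-yl]-3-[3-(prop-2-en-1-yloxy)phenoxy]propan-2-yl methanesulfonate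
Conditions: MsCl, Et3N, CH2Cl2, 0 °C
Reagents that add atoms: methanesulfonyl chloride CS(=O)(=O)Cl
Why: O-sulfonylation proceeds with retention at carbon and turns the hydroxyl into a leaving group that should be stable in non-ionising media.

Step 8
Reactants: 13 (2R)-1-[2,2-dimethyl-8-(3-methylbut-2-en-1-yl)-7-(prop-2-en-1-yloxy)-2H-chromen-6-yl]-3-[3-(prop-2-en-1-yloxy)phenoxy]propan-2-yl methanesulfonate
Product: 15 (3R)-3-[2,2-dimethyl-8-(3-methylbut-2-en-1-yl)-7-(prop-2-en-1-yloxy)-2H-chromen-6-yl]-7-(prop-2-en-1-yloxy)-3,4-dihydro-2H-chromene, via phenonium ion 14 (not isolated)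
Conditions: (CF3)2CHOH, 2,6-di-tert-butyl-4-methylpyridine, 40 °C
Reagents that add atoms: none
Why: Proposed new method: In the strongly ionising, non-nucleophilic solvent the mesylate should leave with anchimeric assistance from ring B, whose ipso carbon C1' attacks C3 from the rear to give the spiro-cyclopropane phenonium ion 14, and C4a of ring A then opens the three-membered ring at its CH2 carbon C4, so that ring B ends on C3 and C4 on ring A (net 1,2-aryl shift plus Friedel–Crafts alkylation). The closest known reaction types are solvolytic 1,2-aryl shifts through phenonium ions, the opening of phenonium ions by arenes in fluorinated alcohols, and the 6-endo epoxide–arene cyclisation of aryl glycidyl ethers to chroman-3-ols, of which this is the carbon analogue. Ring C closes in a 6-endo-tet mode (attack on the distal carbon of the three-membered ring), the 5-exo alternative at C3 being disfavoured by the strained approach of an ortho carbon to the proximal carbon and by the electron-withdrawing CH2OAr group on C3. The only stereocentre, C3, is under substrate control: it is inverted once when C1' displaces the mesylate and no bond to it is broken in the second stage, so (R)-13 maps onto (R)-15. The step needs aryl participation to outrun attack by O2', hydride shift and elimination, which the doubly oxygen-activated C1', the allyl cap on O2', the poorly nucleophilic solvent and the hindered base should secure, and it needs ring closure para and not ortho to O7, which the lower crowding at C4a favours.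

Step 9
Reactants: 15 (3R)-3-[2,2-dimethyl-8-(3-methylbut-2-en-1-yl)-7-(prop-2-en-1-yloxy)-2H-chromen-6-yl]-7-(prop-2-en-1-yloxy)-3,4-dihydro-2H-chromene
Product: 16 (3R)-3-[7-hydroxy-2,2-dimethyl-8-(3-methylbut-2-en-1-yl)-2H-chromen-6-yl]-3,4-dihydro-2H-chromen-7-ol (CNP0331403.1)
Conditions: Pd(PPh3)4 (5 mol %), morpholine, THF, rt
Reagents that add atoms: none
Why: Tsuji–Trost-type deallylation, in which zerovalent palladium ionises both aryl allyl ethers and morpholine traps the π-allyl complexes, works under neutral conditions that should spare the prenyl group next to the freed phenol, the chromene and C3.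

Compound list
1 | 4-bromobenzene-1,3-diol | Oc1ccc(Br)c(O)c1 | starting material
2 | 3-methylbut-2-enal | CC(C)=CC=O | starting material
3 | 6-bromo-2,2-dimethyl-2H-chromen-7-ol | CC1(C)C=Cc2cc(Br)c(O)cc2O1 | intermediate
4 | 1-bromo-3-methylbut-2-ene | CC(C)=CCBr | starting material
5 | 6-bromo-2,2-dimethyl-8-(3-methylbut-2-en-1-yl)-2H-chromen-7-ol | CC1(C)C=Cc2cc(Br)c(O)c(CC=C(C)C)c2O1 | intermediate
6 | 6-bromo-2,2-dimethyl-8-(3-methylbut-2-en-1-yl)-7-(prop-2-en-1-yloxy)-2H-chromene | CC1(C)C=Cc2cc(Br)c(OCC=C)c(CC=C(C)C)c2O1 | intermediate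
7 | benzene-1,3-diol | Oc1cccc(O)c1 | starting material
8 | 3-(prop-2-en-1-yloxy)phenol | C=CCOc1cccc(O)c1 | intermediate
9 | [(2R)-oxiran-2-yl]methyl 3-nitrobenzenesulfonate | O=S(=O)(OC[C@H]1CO1)c1cccc([N+](=O)[O-])c1 | starting material
10 | (2R)-2-{[3-(prop-2-en-1-yloxy)phenoxy]methyl}oxirane | C=CCOc1cccc(OC[C@H]2CO2)c1 | intermediate
11 | [2,2-dimethyl-8-(3-methylbut-2-en-1-yl)-7-(prop-2-en-1-yloxy)-2H-chromen-6-yl]lithium | [Li]c1cc2C=CC(C)(C)Oc2c(CC=C(C)C)c1OCC=C | intermediate
12 | (2R)-1-[2,2-dimethyl-8-(3-methylbut-2-en-1-yl)-7-(prop-2-en-1-yloxy)-2H-chromen-6-yl]-3-[3-(prop-2-en-1-yloxy)phenoxy]propan-2-ol | C=CCOc1cccc(OC[C@H](O)Cc2cc3C=CC(C)(C)Oc3c(CC=C(C)C)c2OCC=C)c1 | intermediate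
13 | methanesulfonate of 12, (2R) | C=CCOc1cccc(OC[C@H](OS(C)(=O)=O)Cc2cc3C=CC(C)(C)Oc3c(CC=C(C)C)c2OCC=C)c1 | intermediate
14 | phenonium ion: spiro-cyclopropane of C1', C3 and C4, C3 already inverted, charge drawn on O4', either spiro epimer | C=CCOc1cccc(OC[C@@H]2CC23C=C4C=CC(C)(C)[O+]=C4C(CC=C(C)C)=C3OCC=C)c1 | intermediate
15 | (3R)-3-[2,2-dimethyl-8-(3-methylbut-2-en-1-yl)-7-(prop-2-en-1-yloxy)-2H-chromen-6-yl]-7-(prop-2-en-1-yloxy)-3,4-dihydro-2H-chromene | CC(C)=CCc1c(OCC=C)c([C@@H]2COc3cc(OCC=C)ccc3C2)cc2c1OC(C)(C)C=C2 | intermediate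
16 | (3R)-3-[7-hydroxy-2,2-dimethyl-8-(3-methylbut-2-en-1-yl)-2H-chromen-6-yl]-3,4-dihydro-2H-chromen-7-ol | CC(C)=CCc1c(O)c([C@@H]2COc3cc(O)ccc3C2)cc2c1OC(C)(C)C=C2 | target

Total step count: 9. Longest linear sequence: 7 (steps 1, 2, 3, 6, 7, 8, 9).

Steps most likely to fail

Step 8 (the labelled step).
- What may go wrong: opening of the bridged ion at C3 instead of C4; hydride shift to the benzylic position before ring closure; participation of O2' with loss of its allyl group; or ring closure ortho to O7.
- Fallback: it uses known chemistry, sets out from 6 and comes back at 15. Ring C is made before the stereocentre, and C3 is then set by reduction.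
- Bromine–lithium exchange of 6 and quenching with 2-isopropoxy-4,4,5,5-tetramethyl-1,3,2-dioxaborolane would give the pinacol boronate F1.
- Commercial 2,4-dihydroxyacetophenone would be allylated at the non-chelated hydroxyl to 4-allyloxy-2-hydroxyacetophenone F2. This would be condensed with DMF dimethyl acetal to the enaminone F3 and cyclised with iodine to 7-allyloxy-3-iodochromone F4.
- Suzuki–Miyaura coupling of F1 and F4 (Pd(dppf)Cl2, K2CO3, dioxane/water) would give the isoflavone F5.
- Asymmetric transfer hydrogenation with dynamic kinetic resolution (RuCl[(R,R)-TsDPEN](p-cymene), HCO2H/Et3N) would reduce the enone double bond and then the ketone to the cis-(3R,4R)-isoflavan-4-ol F6. The isolated and styrenic alkenes should stay untouched.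
- Ionic deoxygenation of the 7-alkoxy-activated benzylic alcohol (Et3SiH, BF3·OEt2, CH2Cl2, −78 °C) would return to 15.

Step 2.
- What may go wrong: alkylation at oxygen instead of carbon, or a second alkylation of the dienone tautomer.
- Fallback: it sets out from 3 and comes back at 5, and replaces direct C-alkylation by a sigmatropic transfer from oxygen.
- O-alkylation of 3 with tert-butyl 2-methylbut-3-en-2-yl carbonate (Pd(PPh3)4, THF, 0 °C) would give the 1,1-dimethylallyl ether F7.
- Aromatic Claisen rearrangement (toluene, 110 °C) can only reach C8 and would deliver the prenyl group there with allyl inversion, giving 5.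

Step 1.
- What may go wrong: condensation at the carbon between the two hydroxyl groups (angular annulation), or a second annulation on the remaining phenol.
- Fallback: it sets out from 1 and comes back at 3, and builds ring D by acylation instead of condensation.
- Friedel–Crafts acylation and oxa-Michael closure of 1 with 3-methylbut-2-enoic acid in P2O5/MeSO3H goes para to a hydroxyl and would give the chromanone F8.
- NaBH4 would reduce it to the chromanol F9, and acid-catalysed dehydration (p-TsOH, toluene, reflux) would give 3.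

Further compounds
F1 | step 8 | 2-[2,2-dimethyl-8-(3-methylbut-2-en-1-yl)-7-(prop-2-en-1-yloxy)-2H-chromen-6-yl]-4,4,5,5-tetramethyl-1,3,2-dioxaborolane | CC1(C)OB(OC1(C)C)c1cc2C=CC(C)(C)Oc2c(CC=C(C)C)c1OCC=C
F2 | step 8 | 1-[2-hydroxy-4-(prop-2-en-1-yloxy)phenyl]ethanone | CC(=O)c1ccc(OCC=C)cc1O
F3 | step 8 | (E)-3-(dimethylamino)-1-[2-hydroxy-4-(prop-2-en-1-yloxy)phenyl]prop-2-en-1-one | CN(C)/C=C/C(=O)c1ccc(OCC=C)cc1O
F4 | step 8 | 3-iodo-7-(prop-2-en-1-yloxy)-4H-chromen-4-one | O=c1c(I)coc2cc(OCC=C)ccc12
F5 | step 8 | 3-[2,2-dimethyl-8-(3-methylbut-2-en-1-yl)-7-(prop-2-en-1-yloxy)-2H-chromen-6-yl]-7-(prop-2-en-1-yloxy)-4H-chromen-4-one | O=c1c(coc2cc(OCC=C)ccc12)-c1cc2C=CC(C)(C)Oc2c(CC=C(C)C)c1OCC=C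
F6 | step 8 | (3R,4R)-3-[2,2-dimethyl-8-(3-methylbut-2-en-1-yl)-7-(prop-2-en-1-yloxy)-2H-chromen-6-yl]-7-(prop-2-en-1-yloxy)-3,4-dihydro-2H-chromen-4-ol | CC(C)=CCc1c(OCC=C)c([C@@H]2COc3cc(OCC=C)ccc3[C@@H]2O)cc2c1OC(C)(C)C=C2
F7 | step 2 | 6-bromo-2,2-dimethyl-7-[(2-methylbut-3-en-2-yl)oxy]-2H-chromene | CC1(C)C=Cc2cc(Br)c(OC(C)(C)C=C)cc2O1
F8 | step 1 | 6-bromo-7-hydroxy-2,2-dimethyl-2,3-dihydro-4H-chromen-4-one | CC1(C)CC(=O)c2cc(Br)c(O)cc2O1
F9 | step 1 | 6-bromo-2,2-dimethyl-3,4-dihydro-2H-chromene-4,7-diol (racemic) | CC1(C)CC(O)c2cc(Br)c(O)cc2O1
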